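**Plan**

- Atom numbers C1–C21 follow the target chain from the tiglyl methyl to the ring methine next to the ketone, with the lactone oxygen as O17; they are kept for all intermediates.
- Retrosynthesis cuts C13=C14 (Julia–Kocienski olefination), then in the east half C15–C19 (allylic alkylation) and C16–C21 (aldol), in the west half C3–C4 (alkenyllithium), and last C5–C6 and C11–C12 together.
- Enabling feature: ring carbons C6–C11 bear H, CH3, H, CH3, H, CH3 in turn, the substitution pattern of mesitylene, and cyclobutane carbons C5 and C12 with their trans carbon substituents C4 and C13 form the skeleton of a mesaconate diester. One arene–alkene ortho [2+2] photocycloaddition therefore builds the whole west carbocycle.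
- Forward: the cyclobutane ring forms first (step 1) and the west side chains are grown (steps 2–9). The east δ-lactone and then the oxabicyclo[2.2.1]heptane are closed (steps 10–14), the halves are joined at C13=C14 (step 15), and the silyl ether is removed (step 16).
- Stereochemistry: C5, C6, C11, C12 relative from the suprafacial cycloaddition and absolute from an enzymatic resolution; C4 from a CBS reduction; C16 and C21 from an auxiliary-controlled anti aldol; C19 and C15 from the bicyclisation; the E geometry of C13=C14 from the olefination.

Key step: step 1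

Assumption: (E)-4-acetoxy-2-methylbut-2-enal, the C5 aldehyde used in step 11, is taken as purchasable (an industrial vitamin A intermediate), as are (R)-4-benzyl-3-propionyloxazolidin-2-one and geometrically pure (E)-2-bromobut-2-ene.

**Route**

Step 1
Reactants: 1 mesitylene; 2 dimethyl mesaconate
Product: 3 racemic west diester (dimethyl 1,3,5,7-tetramethylbicyclo[4.2.0]octa-2,4-diene-7,8-dicarboxylate; cis-fused, C4 ester exo, C13 ester endo)
Conditions: hν (254 nm, low-pressure Hg lamp), 2 (0.2 M) in neat degassed 1, FEP flow reactor, 10 °C, low conversion per pass, recycle of 1 and 2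
Reagents that add atoms: none
Why: Proposed new method: light absorbed by the arene should give singlet-excited mesitylene, which forms a polar exciplex with the electron-poor alkene (arene as donor) that collapses across one ring bond to the C5–C6 and C11–C12 bonds; the closest known reaction type is the ortho [2+2] photocycloaddition of acceptor alkenes such as acrylonitrile or maleic anhydride derivatives to benzene and alkylbenzenes. The one ring that closes, the cyclobutane, arises by an intermolecular [2π+2π] cycloaddition that is suprafacial on both partners and leaves the other two double bonds of the arene as the cyclohexa-1,3-diene. C5 and C12 keep the E geometry of the alkene (C4 and C13 trans) because the singlet path has no freely rotating biradical, and C6 and C11 become cis-fused because both bonds form on one face of the ring. The step needs ortho instead of meta addition, which the donor–acceptor character of the pair should secure, and it has no site problem because all six ring bonds of mesitylene are equivalent. It also needs the orientation in which the fully substituted alkene carbon C5 bonds to a ring CH (avoiding vicinal quaternary centres) and the C13 ester sits over the ring (endo); both rest on steric and exciplex-overlap arguments and are the open points. Low conversion per pass should spare the photolabile diene, and an adduct with the opposite ring-fusion face would be the valence isomer reachable through the common cyclooctatriene on gentle heating, so it could be equilibrated and recycled.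

Step 2
Reactants: 3 racemic west diester
Product: 4 west monoacid (C13 CO2H, C4 CO2Me; single enantiomer with C5, C6, C11, C12 as in the target)
Conditions: pig liver esterase, phosphate buffer pH 7.5/acetone 9:1, 25 °C, pH-stat (1 M NaOH), stopped below half conversion; HCl to pH 3, extraction
Reagents that add atoms: water (O)
Why: Enzymatic kinetic resolution by ester hydrolysis, in which the esterase should accept only the unhindered C13 ester on the secondary cyclobutane carbon (the C4 ester sits on a quaternary centre) and only one antipode of 3, so that the wanted enantiomer is collected as the acid and the absolute configuration of C5, C6, C11 and C12 is fixed here.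

Step 3
Reactants: 4 west monoacid
Product: 6 west hydroxy ester (C13 CH2OH, C4 CO2Me), via acyl imidazolide 5 (not isolated)
Conditions: 1,1'-carbonyldiimidazole, THF, 23 °C; then NaBH4, H2O, 0 °C
Reagents that add atoms: none
Why: Chemoselective reduction of a carboxylic acid through its acyl imidazolide with NaBH4, which leaves the hindered methyl ester and the diene untouched and forms no stereocentre, C12 already being trans to C4 and thus in its preferred configuration.

Step 4
Reactants: 6 west hydroxy ester; 7 (E)-2-bromobut-2-ene
Product: 9 west hydroxy enone (C4 ketone carrying the (E)-but-2-en-2-yl group), via alkenyllithium 8 (not isolated)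
Conditions: 7 (2.6 equiv), t-BuLi (5.2 equiv), Et2O, −78 °C; then 6, THF, −78 → −40 °C; AcOH quench at −78 °C
Reagents that add atoms: none
Why: Ketone synthesis by addition of an alkenyllithium to an ester, in which bromine–lithium exchange keeps the alkene geometry, one equivalent of 8 deprotonates the hydroxyl, the lithium hemiketal of the neopentyl-type ester should persist until the cold quench, and the resulting tert-alkyl alkenyl ketone is too hindered for a second addition; no stereocentre is formed.

Step 5
Reactants: 9 west hydroxy enone
Product: 10 west diol ((4R)-allylic alcohol, C13 CH2OH)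
Conditions: (S)-2-methyl-CBS-oxazaborolidine (0.3 equiv), catecholborane (3 equiv), toluene, −78 → −40 °C; aqueous NaOH work-up
Reagents that add atoms: none
Why: Corey–Bakshi–Shibata reduction under reagent control, in which the quaternary C5 side should act as the large and the planar 1-methylpropenyl group as the small substituent, so that the (S)-catalyst delivers hydride to the face giving the (4R) carbinol (the bicycle itself offers little facial bias), while catecholborane at low temperature leaves the diene alone.

Step 6
Reactants: 10 west diol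
Product: 11 west hydroxy sulfide (C13 CH2–S–(1-phenyl-1H-tetrazol-5-yl))
Conditions: 1-phenyl-1H-tetrazole-5-thiol (1.1 equiv), PPh3, DIAD, THF, 0 °C
Reagents that add atoms: 1-phenyl-1H-tetrazole-5-thiol (Sc1nnnn1-c1ccccc1)
Why: Mitsunobu thioetherification, which should activate only the primary C13 hydroxyl because the secondary allylic C4 hydroxyl next to the quaternary C5 is too hindered to form the oxyphosphonium ion, the thiol then displacing by SN2 at a carbon that is not a stereocentre.

Step 7
Reactants: 11 west hydroxy sulfide
Product: 12 west silyl ether sulfide (C4 O-TBS)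
Conditions: TBSOTf, 2,6-lutidine, CH2Cl2, −78 → 0 °C
Reagents that add atoms: tert-butyldimethylsilyl triflate (CC(C)(C)[Si](C)(C)OS(=O)(=O)C(F)(F)F)
Why: Silylation of a hindered secondary alcohol with a silyl triflate and a non-nucleophilic base, which masks the C4 hydroxyl against hydroxyl-directed epoxidation in step 8 and against the bases of steps 9 and 15 without touching a stereocentre.

Step 8
Reactants: 12 west silyl ether sulfide
Product: 13 west primary sulfone
Conditions: (NH4)6Mo7O24·4H2O (0.2 equiv), 30% H2O2, EtOH, 0 → 23 °C
Reagents that add atoms: hydrogen peroxide (OO)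
Why: Molybdate-catalysed oxidation of a sulfide to the sulfone, in which sulfur should be oxidised much faster than the trisubstituted alkenes and no stereocentre changes.

Step 9
Reactants: 13 west primary sulfone
Product: 15 west secondary sulfone (C13 methylated; mixture of C13 epimers), via potassium sulfonyl carbanion 14 (not isolated)
Conditions: MeI (5 equiv), KN(SiMe3)2 (1.1 equiv, added last), THF, −78 °C
Reagents that add atoms: iodomethane (CI)
Why: α-Alkylation of a sulfone, with the carbanion generated in the presence of MeI to suppress self-condensation of the tetrazolyl sulfone; the new C13 centre forms as an epimer mixture, which is immaterial because C13 becomes sp2 in step 15.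

Step 10
Reactants: 16 (R)-4-benzyl-3-propionyloxazolidin-2-one; 17 propionyl chloride
Product: 19 (R)-4-benzyl-3-[(S)-2-methyl-3-oxopentanoyl]oxazolidin-2-one, via lithium enolate 18 (not isolated)
Conditions: LiN(i-Pr)2, THF, −78 °C; then 17, −78 °C
Reagents that add atoms: none
Why: C-Acylation of the chelated (Z)-lithium enolate of the acyloxazolidinone on the face opposite the benzyl group sets the (S) methyl centre (the later C19, needed only to steer the aldol), and allylic strain keeps the β-ketoimide from enolising.

Step 11
Reactants: 19 β-ketoimide; 20 (E)-4-acetoxy-2-methylbut-2-enal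
Product: 22 anti,anti aldol adduct ((R)-4-benzyl-3-[(2S,4R,5S,6E)-8-acetoxy-5-hydroxy-2,4,6-trimethyl-3-oxooct-6-enoyl]oxazolidin-2-one), via boron enolate 21 (not isolated)
Conditions: (c-C6H11)2BCl, EtNMe2, Et2O, 0 °C; then 20, −78 → −20 °C; pH 7 buffer, MeOH, H2O2, 0 °C
Reagents that add atoms: none
Why: Anti-selective Evans boron aldol reaction of a β-ketoimide, in which the (E)-enolate formed on the ethyl side reacts through a chair transition state whose facial choice is dictated by the C2 methyl centre, so that the 2,4-anti-4,5-anti adduct should form with C16 (S) and C21 (R) as in the target.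

Step 12
Reactants: 22 anti,anti aldol adduct
Product: 23 keto lactone ((5R,6S)-6-[(E)-4-acetoxybut-2-en-2-yl]-3,5-dimethyloxane-2,4-dione)
Conditions: i-Pr2NEt, DMAP (0.1 equiv), CH2Cl2, 23 °C
Reagents that add atoms: none
Why: Lactonisation by intramolecular acyl transfer, the C16 hydroxyl attacking the imide carbonyl in a 6-exo-trig closure and expelling the oxazolidinone, which leaves C16 and C21 unchanged (substituents trans) and turns C19 into an enolisable centre whose configuration no longer matters.

Step 13
Reactants: 23 keto lactone
Product: 24 vinyl ketolactone ((1S,4S,6R,7S)-7-ethenyl-4,6,7-trimethyl-2-oxabicyclo[2.2.1]heptane-3,5-dione)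
Conditions: Pd(PPh3)4 (5 mol %), Et3N, THF, 40 °C
Reagents that add atoms: none
Why: Intramolecular Tsuji–Trost allylic alkylation, in which zerovalent palladium ionises the primary allylic acetate and the enolate carbon C19 attacks the substituted allyl terminus C15 across the lactone ring (5-exo for both new five-membered rings); C19 is fixed by the bridge, and C15 should form with the vinyl group on the side of C20/C21 because the reacting rotamer that turns the C15 methyl toward the ring oxygen O17 and the flat allyl CH toward C21 has the least A(1,2) strain.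

Step 14
Reactants: 24 vinyl ketolactone
Product: 26 east aldehyde ((1S,4S,6R,7S)-4,6,7-trimethyl-3,5-dioxo-2-oxabicyclo[2.2.1]heptane-7-carbaldehyde), via ozonide 25 (not isolated)
Conditions: O3, CH2Cl2, −78 °C; then PPh3, −78 → 23 °C
Reagents that add atoms: ozone ([O-][O+]=O)
Why: Ozonolysis of the only alkene with reductive work-up should give the non-enolisable C14 aldehyde without touching any stereocentre.

Step 15
Reactants: 15 west secondary sulfone; 26 east aldehyde
Product: 28 O-TBS shimalactone B, via potassium sulfonyl carbanion 27 (not isolated)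
Conditions: KN(SiMe3)2 (1.05 equiv), DME, −60 °C; then 26, −60 → 0 °C
Reagents that add atoms: none
Why: Julia–Kocienski olefination, in which the carbanion adds to the aldehyde and Smiles rearrangement with loss of SO2 and the tetrazolone forms C13=C14; the E isomer (bulky C12 and C15 trans) should dominate because addition of the hindered partners is reversible and elimination runs through the less congested adduct, while premetalation keeps free base away from the β-keto lactone.

Step 16
Reactants: 28 O-TBS shimalactone B
Product: 29 shimalactone B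
Conditions: HF·pyridine, pyridine, THF, 0 → 23 °C
Reagents that add atoms: none
Why: Fluoride-mediated desilylation under buffered, non-basic conditions should free the C4 hydroxyl without ionising the allylic carbinol or opening the β-keto lactone, giving the target with every stereocentre in place.

**Compound list**

1 | mesitylene (1,3,5-trimethylbenzene) | Cc1cc(C)cc(C)c1 | starting material
2 | dimethyl mesaconate (dimethyl (E)-2-methylbut-2-enedioate) | COC(=O)/C=C(\C)C(=O)OC | starting material
3 | west diester, dimethyl 1,3,5,7-tetramethylbicyclo[4.2.0]octa-2,4-diene-7,8-dicarboxylate, racemic, relative configuration (1S*,6R*,7S*,8S*), one enantiomer drawn | COC(=O)[C@@]1(C)[C@@H]2C(C)=CC(C)=C[C@]2(C)[C@@H]1C(=O)OC | intermediate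
4 | west monoacid, C13 carboxylic acid and C4 methyl ester of 3, single enantiomer as drawn | COC(=O)[C@@]1(C)[C@@H]2C(C)=CC(C)=C[C@]2(C)[C@@H]1C(=O)O | intermediate
5 | acyl imidazolide of 4 | COC(=O)[C@@]1(C)[C@@H]2C(C)=CC(C)=C[C@]2(C)[C@@H]1C(=O)n1ccnc1 | intermediate
6 | west hydroxy ester (C13 CH2OH, C4 CO2Me) | COC(=O)[C@@]1(C)[C@@H]2C(C)=CC(C)=C[C@]2(C)[C@@H]1CO | intermediate
7 | (E)-2-bromobut-2-ene | C/C=C(\C)Br | starting material
8 | (Z)-but-2-en-2-yllithium | C/C=C(\C)[Li] | intermediate
9 | west hydroxy enone (C4 ketone with (E)-but-2-en-2-yl, C13 CH2OH) | C/C=C(\C)C(=O)[C@@]1(C)[C@@H]2C(C)=CC(C)=C[C@]2(C)[C@@H]1CO | intermediate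
10 | west diol ((4R)-carbinol, C13 CH2OH) | C/C=C(\C)[C@@H](O)[C@@]1(C)[C@@H]2C(C)=CC(C)=C[C@]2(C)[C@@H]1CO | intermediate
11 | west hydroxy sulfide (C13 CH2–S–(1-phenyl-1H-tetrazol-5-yl)) | C/C=C(\C)[C@@H](O)[C@@]1(C)[C@@H]2C(C)=CC(C)=C[C@]2(C)[C@@H]1CSc1nnnn1-c1ccccc1 | intermediate
12 | west silyl ether sulfide (C4 O-TBS) | C/C=C(\C)[C@@H](O[Si](C)(C)C(C)(C)C)[C@@]1(C)[C@@H]2C(C)=CC(C)=C[C@]2(C)[C@@H]1CSc1nnnn1-c1ccccc1 | intermediate
13 | west primary sulfone | C/C=C(\C)[C@@H](O[Si](C)(C)C(C)(C)C)[C@@]1(C)[C@@H]2C(C)=CC(C)=C[C@]2(C)[C@@H]1CS(=O)(=O)c1nnnn1-c1ccccc1 | intermediate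
14 | potassium α-sulfonyl carbanion of 13 | C/C=C(\C)[C@@H](O[Si](C)(C)C(C)(C)C)[C@@]1(C)[C@@H]2C(C)=CC(C)=C[C@]2(C)[C@@H]1[CH-]S(=O)(=O)c1nnnn1-c1ccccc1.[K+] | intermediate
15 | west secondary sulfone (C13 bears CH3; C13 epimers) | C/C=C(\C)[C@@H](O[Si](C)(C)C(C)(C)C)[C@@]1(C)[C@@H]2C(C)=CC(C)=C[C@]2(C)[C@@H]1C(C)S(=O)(=O)c1nnnn1-c1ccccc1 | intermediate
16 | (R)-4-benzyl-3-propionyloxazolidin-2-one | CCC(=O)N1[C@H](Cc2ccccc2)COC1=O | starting material
17 | propionyl chloride | CCC(=O)Cl | starting material
18 | lithium (Z)-enolate of 16 | C/C=C(\O[Li])N1[C@H](Cc2ccccc2)COC1=O | intermediate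
19 | (R)-4-benzyl-3-[(S)-2-methyl-3-oxopentanoyl]oxazolidin-2-one | CCC(=O)[C@H](C)C(=O)N1[C@H](Cc2ccccc2)COC1=O | intermediate
20 | (E)-4-acetoxy-2-methylbut-2-enal | CC(=O)OC/C=C(\C)C=O | starting material
21 | dicyclohexylboron (E)-enolate of 19 | C/C=C(/OB(C1CCCCC1)C1CCCCC1)[C@H](C)C(=O)N1[C@H](Cc2ccccc2)COC1=O | intermediate
22 | (R)-4-benzyl-3-[(2S,4R,5S,6E)-8-acetoxy-5-hydroxy-2,4,6-trimethyl-3-oxooct-6-enoyl]oxazolidin-2-one | CC(=O)OC/C=C(\C)[C@@H](O)[C@@H](C)C(=O)[C@H](C)C(=O)N1[C@H](Cc2ccccc2)COC1=O | intermediate
23 | (5R,6S)-6-[(E)-4-acetoxybut-2-en-2-yl]-3,5-dimethyloxane-2,4-dione (keto form drawn, C3 not fixed) | CC(=O)OC/C=C(\C)[C@H]1OC(=O)C(C)C(=O)[C@@H]1C | intermediate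
24 | (1S,4S,6R,7S)-7-ethenyl-4,6,7-trimethyl-2-oxabicyclo[2.2.1]heptane-3,5-dione | C=C[C@]1(C)[C@H]2OC(=O)[C@]1(C)C(=O)[C@@H]2C | intermediate
25 | secondary ozonide (1,2,4-trioxolane) of 24 | O1COOC1[C@]2(C)[C@H]3OC(=O)[C@]2(C)C(=O)[C@@H]3C | intermediate
26 | (1S,4S,6R,7S)-4,6,7-trimethyl-3,5-dioxo-2-oxabicyclo[2.2.1]heptane-7-carbaldehyde | O=C[C@]1(C)[C@H]2OC(=O)[C@]1(C)C(=O)[C@@H]2C | intermediate
27 | potassium α-sulfonyl carbanion of 15 | C/C=C(\C)[C@@H](O[Si](C)(C)C(C)(C)C)[C@@]1(C)[C@@H]2C(C)=CC(C)=C[C@]2(C)[C@@H]1[C-](C)S(=O)(=O)c1nnnn1-c1ccccc1.[K+] | intermediate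
28 | O-TBS shimalactone B | C/C=C(\C)[C@@H](O[Si](C)(C)C(C)(C)C)[C@@]1(C)[C@@H]2C(C)=CC(C)=C[C@]2(C)[C@@H]1/C(C)=C/[C@]1(C)[C@H]2OC(=O)[C@]1(C)C(=O)[C@@H]2C | intermediate
29 | shimalactone B | C/C=C(\C)[C@@H](O)[C@@]1(C)[C@@H]2C(C)=CC(C)=C[C@]2(C)[C@@H]1/C(C)=C/[C@]1(C)[C@H]2OC(=O)[C@]1(C)C(=O)[C@@H]2C | target

**Step count**

Total: 16 steps. Longest linear sequence: 11 steps (steps 1–9, 15, 16); the east branch (steps 10–14) has 5 steps.

**Steps most likely to fail**

1. Step 1 (photocycloaddition).
   - Risk: the exciplex may relax by E/Z isomerisation of the alkene, add in the meta mode or in the wrong orientation or facial sense, and the diene may be consumed by secondary photolysis.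
   - Fallback (known chemistry: Stille coupling followed by thermal 8π conrotatory and 6π disrotatory electrocyclisation): it sets out from aldehyde 20 and returns at hydroxy ester 6, replacing steps 1–3.
   - Compound 20 is converted by the Z-selective α-iodoethylidene Wittig reaction (ethyltriphenylphosphonium iodide, n-BuLi, I2, then NaN(SiMe3)2, THF, −78 °C) into (2E,4Z)-5-iodo-3-methylhexa-2,4-dien-1-yl acetate F1.
   - Separately, purchased propargyl alcohol is carbomagnesiated (MeMgBr, CuI) and the alkenylmagnesium species quenched with Bu3SnCl to give (Z)-2-methyl-3-(tributylstannyl)prop-2-en-1-ol F2.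
   - F2 is oxidised with MnO2 to (Z)-2-methyl-3-(tributylstannyl)prop-2-enal F3 and extended by Wittig reaction with methyl 2-(triphenylphosphoranylidene)propanoate to methyl (2E,4Z)-2,4-dimethyl-5-(tributylstannyl)penta-2,4-dienoate F4.
   - Stille coupling of F4 with F1 (Pd2(dba)3, AsPh3, NMP, 40 °C) should give methyl (2E,4Z,6Z,8E)-10-acetoxy-2,4,6,8-tetramethyldeca-2,4,6,8-tetraenoate F5.
   - F5 should close in the flask to methyl trans-8-(acetoxymethyl)-1,3,5,7-tetramethylcycloocta-1,3,5-triene-7-carboxylate F6 and then to the racemic acetate of 6, F7; the two ring-fusion diastereomers interconvert through F6 and the unwanted one is re-equilibrated.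
   - Kinetic resolution of F7 by lipase-catalysed hydrolysis of the primary acetate (Candida antarctica lipase B, buffer/MTBE) then gives 6.

2. Step 15 (Julia–Kocienski union).
   - Risk: the hindered secondary sulfonyl carbanion may add slowly or reversibly to the neopentyl aldehyde, the alkoxide formed may open the β-keto lactone by retro-Claisen cleavage, and the E/Z ratio may be low.
   - Fallback (base-free union by olefin cross-metathesis): it sets out from sulfone 15 and vinyl ketolactone 24 and returns at 28.
   - Julia–Kocienski methylenation of 15 (KN(SiMe3)2, then monomeric formaldehyde) gives the isopropenyl compound F8 (C12–C(CH3)=CH2, otherwise as 15).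
   - Cross-metathesis of F8 with an excess of 24 (second-generation Hoveyda–Grubbs catalyst RuCl2(H2IMes)(=CH-C6H4-2-O-i-Pr), toluene, 60 °C, ethylene removed) would give 28 with the thermodynamically preferred E geometry.
   - This coupling of two hindered alkenes is expected to be slow.

3. Step 2 (enzymatic resolution).
   - Risk: the esterase may not accept the congested bicycle, may hydrolyse with low enantioselectivity, or may prefer the unwanted antipode.
   - Fallback (classical resolution): it sets out from 3 and returns at 4.
   - Saponification with one equivalent of LiOH (THF/H2O, 0 °C) should cleave only the unhindered C13 ester and give the racemic monoacid F9.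
   - Crystallisation with the enantiomer of 1-phenylethylamine that gives the less soluble salt with the wanted acid should deliver the 1-phenylethylammonium salt of 4, F10.
   - Acidification with dilute HCl releases 4.

Further compounds
F1 | step 1 | (2E,4Z)-5-iodo-3-methylhexa-2,4-dien-1-yl acetate | CC(=O)OC/C=C(\C)/C=C(\I)C
F2 | step 1 | (Z)-2-methyl-3-(tributylstannyl)prop-2-en-1-ol | CCCC[Sn](CCCC)(CCCC)/C=C(/C)CO
F3 | step 1 | (Z)-2-methyl-3-(tributylstannyl)prop-2-enal | CCCC[Sn](CCCC)(CCCC)/C=C(/C)C=O
F4 | step 1 | methyl (2E,4Z)-2,4-dimethyl-5-(tributylstannyl)penta-2,4-dienoate | COC(=O)/C(C)=C/C(C)=C\[Sn](CCCC)(CCCC)CCCC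
F5 | step 1 | methyl (2E,4Z,6Z,8E)-10-acetoxy-2,4,6,8-tetramethyldeca-2,4,6,8-tetraenoate | COC(=O)/C(C)=C/C(C)=C\C(C)=C/C(C)=C/COC(C)=O
F6 | step 1 | methyl trans-8-(acetoxymethyl)-1,3,5,7-tetramethylcycloocta-1,3,5-triene-7-carboxylate (racemic, one enantiomer drawn) | COC(=O)[C@@]1(C)C=C(C)C=C(C)C=C(C)[C@@H]1COC(C)=O
F7 | step 1 | racemic acetate of 6, methyl 8-(acetoxymethyl)-1,3,5,7-tetramethylbicyclo[4.2.0]octa-2,4-diene-7-carboxylate (one enantiomer drawn) | COC(=O)[C@@]1(C)[C@@H]2C(C)=CC(C)=C[C@]2(C)[C@@H]1COC(C)=O
F8 | step 15 | west isopropenyl compound (C12 bears C(CH3)=CH2, C4 O-TBS) | C/C=C(\C)[C@@H](O[Si](C)(C)C(C)(C)C)[C@@]1(C)[C@@H]2C(C)=CC(C)=C[C@]2(C)[C@@H]1C(C)=C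
F9 | step 2 | racemic west monoacid (one enantiomer drawn) | COC(=O)[C@@]1(C)[C@@H]2C(C)=CC(C)=C[C@]2(C)[C@@H]1C(=O)O
F10 | step 2 | 1-phenylethylammonium salt of 4 (one enantiomer of the amine, drawn without its configuration) | COC(=O)[C@@]1(C)[C@@H]2C(C)=CC(C)=C[C@]2(C)[C@@H]1C(=O)[O-].CC([NH3+])c1ccccc1
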